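**Assumption:** albanin A has no stereocentre, so the achiral compound itself is the target and no stereocontrol is needed. The E enone geometry of 8 is erased in step 5.

## Retrosynthetic overview

1. Albanin A ⇒ ring C closed last through the O1–C2 bond: a palladium-catalysed deallylative oxa-Michael/transfer dehydrogenation of the penta-O-allyl α-prenyl chalcone 8, followed in the same flask by removal of the remaining allyl ethers.
2. 8 ⇒ Claisen–Schmidt condensation of α-prenyl ketone 5 with aldehyde 7.
3. 5 ⇒ enolate prenylation of tri-O-allyl phloroacetophenone 3; 3 and 7 ⇒ O-allylation of commercial 1 and 6.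
4. Rings A and B are bought; ring C is the only ring formed (step 5). The allyl groups serve as protecting groups and one of them as the hydrogen acceptor.

## Route

**Step 1**
Reactants: 1 2',4',6'-trihydroxyacetophenone; 2 allyl bromide
Product: 3 1-[2,4,6-tris(allyloxy)phenyl]ethanone
Conditions: 2 (3.6 equiv), K2CO3 (4.5 equiv), DMF, 60 °C
Reagents that add atoms: allyl bromide (2), C=CCBr
Why: Williamson ether synthesis; the carbonate-generated phenoxides alkylate on oxygen in DMF, excess bromide at 60 °C also captures the hydrogen-bonded ortho hydroxyls, and the temperature is far below that of an aromatic Claisen rearrangement.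

**Step 2**
Reactants: 3 1-[2,4,6-tris(allyloxy)phenyl]ethanone; 4 prenyl bromide
Product: 5 5-methyl-1-[2,4,6-tris(allyloxy)phenyl]hex-4-en-1-one
Conditions: LiN(iPr)2 (LDA, 1.05 equiv), THF, −78 °C; then 4 (1.0 equiv), −78 to 0 °C
Reagents that add atoms: prenyl bromide (4), CC(C)=CCBr
Why: Kinetic lithium enolate alkylation; with all phenols capped the methyl ketone is the only acidic site, and SN2 attack at the primary carbon of the allylic bromide gives the linear prenyl chain, one equivalent of bromide at low temperature limiting double alkylation.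

**Step 3**
Reactants: 6 2,4-dihydroxybenzaldehyde; 2 allyl bromide
Product: 7 2,4-bis(allyloxy)benzaldehyde
Conditions: 2 (2.5 equiv), K2CO3 (3 equiv), DMF, 60 °C
Reagents that add atoms: allyl bromide (2), C=CCBr
Why: Williamson ether synthesis of both phenols, the chelated ortho hydroxyl included, under the same conditions as step 1.

**Step 4**
Reactants: 5 5-methyl-1-[2,4,6-tris(allyloxy)phenyl]hex-4-en-1-one; 7 2,4-bis(allyloxy)benzaldehyde
Product: 8 (2E)-3-[2,4-bis(allyloxy)phenyl]-2-(3-methylbut-2-en-1-yl)-1-[2,4,6-tris(allyloxy)phenyl]prop-2-en-1-one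
Conditions: KOH (aq. 50 %), EtOH, 50 °C
Reagents that add atoms: none
Why: Claisen–Schmidt (crossed aldol) condensation; the aldehyde cannot enolise, the ketone has one enolisable position, and E1cB dehydration gives the E enone (aryl trans to the carbonyl), which cannot close prematurely to a flavanone because no ortho hydroxyl is free.

**Step 5**
Reactants: 8 (2E)-3-[2,4-bis(allyloxy)phenyl]-2-(3-methylbut-2-en-1-yl)-1-[2,4,6-tris(allyloxy)phenyl]prop-2-en-1-one
Product: 10 albanin A, via tetra-O-allyl albanin A 9 (not isolated)
Conditions: Pd(OAc)2 (5 mol %), dppe (5 mol %), MeCN, 80 °C; then morpholine (10 equiv), Pd(PPh3)4 (2 mol %), 50 °C; aq. citric acid work-up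
Reagents that add atoms: none
Why: Proposed new method: zerovalent palladium (formed in situ from Pd(OAc)2/dppe) ionises an aryl allyl ether ortho to the ketone, the best leaving group because its phenoxide is a vinylogous carboxylate; the freed ring A phenoxide closes ring C by 6-endo oxa-Michael addition to the enone (the new O1–C2 bond); the resulting allylpalladium enolate, hindered at its fully substituted carbon against C-allylation in MeCN, undergoes β-hydride elimination of H-2 and releases propene, so one allyl group is the built-in hydrogen acceptor and the aromatic 4-pyranone is the thermodynamic sink (both enone isomers and both equivalent ortho ethers converge); morpholine then removes the four remaining allyl ethers by Tsuji–Trost transfer without touching the C-prenyl group; the closest known reactions are the Tsuji palladium-catalysed dehydrogenation of allyl enol carbonates and allyl β-keto esters to enones and the palladium/amine deallylation of aryl allyl ethers.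

## Compound list

1 | 2',4',6'-trihydroxyacetophenone | CC(=O)c1c(O)cc(O)cc1O | starting material
2 | allyl bromide (3-bromoprop-1-ene) | C=CCBr | starting material
3 | 1-[2,4,6-tris(allyloxy)phenyl]ethanone | CC(=O)c1c(OCC=C)cc(OCC=C)cc1OCC=C | intermediate
4 | prenyl bromide (1-bromo-3-methylbut-2-ene) | CC(C)=CCBr | starting material
5 | 5-methyl-1-[2,4,6-tris(allyloxy)phenyl]hex-4-en-1-one | CC(C)=CCCC(=O)c1c(OCC=C)cc(OCC=C)cc1OCC=C | intermediate
6 | 2,4-dihydroxybenzaldehyde | O=Cc1ccc(O)cc1O | starting material
7 | 2,4-bis(allyloxy)benzaldehyde | O=Cc1ccc(OCC=C)cc1OCC=C | intermediate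
8 | (2E)-3-[2,4-bis(allyloxy)phenyl]-2-(3-methylbut-2-en-1-yl)-1-[2,4,6-tris(allyloxy)phenyl]prop-2-en-1-one | O=C(/C(CC=C(C)C)=C/c1ccc(OCC=C)cc1OCC=C)c1c(OCC=C)cc(OCC=C)cc1OCC=C | intermediate
9 | tetra-O-allyl albanin A: 5,7-bis(allyloxy)-2-[2,4-bis(allyloxy)phenyl]-3-(3-methylbut-2-en-1-yl)-4H-chromen-4-one | CC(C)=CCc1c(-c2ccc(OCC=C)cc2OCC=C)oc2cc(OCC=C)cc(OCC=C)c2c1=O | intermediate (not isolated)
10 | albanin A: 2-(2,4-dihydroxyphenyl)-5,7-dihydroxy-3-(3-methylbut-2-en-1-yl)-4H-chromen-4-one | CC(C)=CCc1c(-c2ccc(O)cc2O)oc2cc(O)cc(O)c2c1=O | target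

## Step count and risks

Total steps: 5. Longest linear sequence: 4 (steps 1, 2, 4, 5).

**Step 5 (the proposed new step).** Three things can go wrong. The allylpalladium enolate may C-allylate at C-3. The electron-rich ring A phenoxide may be C-allylated irreversibly. Ionisation of the aryl allyl ether may be too slow without a scavenger. The fallback uses known chemistry only, sets out from 5 and 7 and comes back at 10. The lithium enolate of 5 (LiN(iPr)2, THF, −78 °C) is added to 7 to give the β-hydroxy ketone aldol adduct F3, which is quenched cold. Dess–Martin periodinane (CH2Cl2, NaHCO3, 0 °C to rt) oxidises it to the penta-O-allyl 2-prenyl-1,3-diketone F5. Pd(PPh3)4 (5 mol %) with morpholine in THF removes all five allyl ethers to give the pentahydroxy 2-prenyl-1,3-diketone F6. F6 cyclodehydrates in AcOH at 60 °C to 10. Both aryl rings of F6 carry an ortho hydroxyl. Closure of a ring A hydroxyl onto the ring B carbonyl is expected to dominate, because it gives the 5-hydroxy-chelated flavone and the two closures can equilibrate through F6 under acid. This regiochemical question does not exist in the main route, where only ring A can add to the enone.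

**Step 4.** The ketone is hindered (α-branched, di-ortho-substituted) and the aldehyde is electron-rich, so retro-aldol and slow dehydration may stall the thermodynamic condensation. The fallback sets out from 5 and 7 and comes back at 8. A kinetic directed aldol addition (LiN(iPr)2, THF, −78 °C, cold quench) gives the β-hydroxy ketone aldol adduct F3. MsCl/Et3N (CH2Cl2, 0 °C) converts it to the benzylic mesylate F4, which eliminates with DBU at room temperature to 8. Either enone isomer is usable in step 5.

**Step 2.** Proton exchange between product and enolate can give double prenylation and recovered 3. The fallback sets out from 3 and comes back at 5 through a stabilised enolate that alkylates once. NaH and diethyl carbonate (THF, reflux) give the β-keto ester ethyl 3-oxo-3-[2,4,6-tris(allyloxy)phenyl]propanoate F1. K2CO3 and 4 in acetone (reflux) give the mono-C-prenylated β-keto ester F2. KOH in EtOH/H2O, then acidification and warming to 50 °C, hydrolyses and decarboxylates F2 to 5.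

## Further compounds

F1 | step 2 | ethyl 3-oxo-3-[2,4,6-tris(allyloxy)phenyl]propanoate | CCOC(=O)CC(=O)c1c(OCC=C)cc(OCC=C)cc1OCC=C
F2 | step 2 | ethyl 5-methyl-2-[2,4,6-tris(allyloxy)benzoyl]hex-4-enoate (racemic) | CCOC(=O)C(CC=C(C)C)C(=O)c1c(OCC=C)cc(OCC=C)cc1OCC=C
F3 | step 4 | 3-[2,4-bis(allyloxy)phenyl]-3-hydroxy-2-(3-methylbut-2-en-1-yl)-1-[2,4,6-tris(allyloxy)phenyl]propan-1-one (racemic, mixture of diastereomers) | CC(C)=CCC(C(O)c1ccc(OCC=C)cc1OCC=C)C(=O)c1c(OCC=C)cc(OCC=C)cc1OCC=C
F4 | step 4 | methanesulfonate of F3 (racemic, mixture of diastereomers) | CC(C)=CCC(C(OS(C)(=O)=O)c1ccc(OCC=C)cc1OCC=C)C(=O)c1c(OCC=C)cc(OCC=C)cc1OCC=C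
F5 | step 5 | 1-[2,4-bis(allyloxy)phenyl]-2-(3-methylbut-2-en-1-yl)-3-[2,4,6-tris(allyloxy)phenyl]propane-1,3-dione (racemic) | CC(C)=CCC(C(=O)c1ccc(OCC=C)cc1OCC=C)C(=O)c1c(OCC=C)cc(OCC=C)cc1OCC=C
F6 | step 5 | 1-(2,4-dihydroxyphenyl)-2-(3-methylbut-2-en-1-yl)-3-(2,4,6-trihydroxyphenyl)propane-1,3-dione (racemic) | CC(C)=CCC(C(=O)c1ccc(O)cc1O)C(=O)c1c(O)cc(O)cc1O
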